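## Retrosynthetic overview

1. The CH2–CH2 linker is made last but one: the γ-sulfonyl carbanion of hydroazulenone 19 adds to the α-methylene ketone unmasked from 35, the methyl carbinol is made in the same flask, and the sulfone is then removed reductively.
2. Right half 17: the key disconnection is the cyclopentanol C–C bond at the ring fusion, formed by a SmI2 ketyl–enone radical cyclization of keto-dienone 16; this sets the cis ring fusion and the tertiary carbinol together.
3. 16 comes from cyclohexadienone 7 by Cu-catalysed asymmetric conjugate addition and FeCl3 one-carbon ring expansion; 7 comes from a Michael–Claisen dione.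
4. Left half 35: anti cuprate addition to (R)-silyloxy enone 25 sets the quaternary centre, the enolate is thiomethylated, and the oxepane is closed by Shi epoxidation, radical isomerization to the allylic alcohol and Markovnikov alkoxymercuration.
5. Ring order: right half six → seven → five; left half six → oxepane; union last.

Assumption: the sense of induction in the three reagent-controlled steps (6, 12, 15) is assigned from the standard models for the parent substrates; if one proves opposite, the mirror-image ligand or reagent is used.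

## Route

Step 1
Reactants: 1 2-methylpentan-3-one; 2 methyl acrylate
Product: 3 2,4,4-trimethylcyclohexane-1,3-dione
Conditions: KOtBu (1.2 equiv), THF, 0 °C to rt; 1 M HCl
Reagents that add atoms: none
Why: Consecutive Michael–Claisen condensation: the isopropyl-side enolate adds to the acrylate and the ethyl-side enolate then acylates on the ester, the enolisable 1,3-dione being the only irreversible sink (C-2 is enolised, so no stereocentre is set).

Step 2
Reactants: 3 2,4,4-trimethylcyclohexane-1,3-dione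
Product: 4 3-methoxy-2,6,6-trimethylcyclohex-2-en-1-one
Conditions: MeOH, TsOH (cat.), 3 Å sieves, reflux
Reagents that add atoms: methanol (CO)
Why: Acid-catalysed vinylogous ester formation under thermodynamic control, the methoxy group going onto the carbonyl remote from the gem-dimethyl group.

Step 3
Reactants: 4 3-methoxy-2,6,6-trimethylcyclohex-2-en-1-one
Product: 6 2,3,4,4-tetramethylcyclohex-2-en-1-one, via carbinol lithium alkoxide 5 (not isolated)
Conditions: MeLi, Et2O, 0 °C; then 1 M HCl, rt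
Reagents that add atoms: methyllithium ([Li]C); water (O)
Why: Stork–Danheiser alkylative carbonyl transposition: 1,2-addition to the hindered ketone, then acid hydrolysis of the enol ether with loss of water gives the transposed enone.

Step 4
Reactants: 6 2,3,4,4-tetramethylcyclohex-2-en-1-one
Product: 7 2,3,4,4-tetramethylcyclohexa-2,5-dien-1-one
Conditions: IBX (2 equiv), DMSO, 80 °C
Reagents that add atoms: none
Why: IBX dehydrogenation (Nicolaou) on the only enolisable side gives the cross-conjugated dienone.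

Step 5
Reactants: 8 but-3-en-2-one
Product: 9 2-(2-bromoethyl)-2-methyl-1,3-dioxolane
Conditions: HBr (gas), ethane-1,2-diol, 0 °C to rt
Reagents that add atoms: hydrogen bromide (Br); ethane-1,2-diol (OCCO)
Why: Conjugate addition of HBr to the enone with in situ ketalization gives the protected 3-oxobutyl bromide.

Step 6
Reactants: 7 2,3,4,4-tetramethylcyclohexa-2,5-dien-1-one; 9 2-(2-bromoethyl)-2-methyl-1,3-dioxolane
Product: 12 trimethyl{[(6R)-3,4,5,5-tetramethyl-6-[2-(2-methyl-1,3-dioxolan-2-yl)ethyl]cyclohexa-1,3-dien-2-yl]oxy}silane, via Grignard reagent 10 (not isolated), via diorganozinc 11 (not isolated)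
Conditions: 9, Mg, THF; ZnCl2 (0.5 equiv), 1,4-dioxane; then 7, Cu(OTf)2 (2 mol%), (S,R,R)-phosphoramidite from (S)-BINOL and bis[(R)-1-phenylethyl]amine (4 mol%), toluene, −30 °C; TMSOTf, −30 to 0 °C
Reagents that add atoms: trimethylsilyl trifluoromethanesulfonate (C[Si](C)(C)OS(=O)(=O)C(F)(F)F)
Why: Cu/phosphoramidite-catalysed asymmetric conjugate addition (Feringa) to the only unsubstituted enone β-carbon; the ligand sets the 6R centre (same facial sense as with cyclohex-2-enone) and the zinc enolate is trapped regiospecifically as the silyl enol ether.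

Step 7
Reactants: 12 silyl dienol ether
Product: 13 (5R)-2,3,4,4-tetramethyl-5-[2-(2-methyl-1,3-dioxolan-2-yl)ethyl]-1-(trimethylsilyloxy)bicyclo[4.1.0]hept-2-ene (cyclopropane CH2 anti to the side chain)
Conditions: Zn–Cu couple, CH2I2, Et2O, reflux; pyridine work-up
Reagents that add atoms: diiodomethane (ICI)
Why: Simmons–Smith cyclopropanation, selective for the electron-rich silyl enol ether double bond of the 2-silyloxy diene and anti to the side chain (the two new centres are destroyed in step 8).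

Step 8
Reactants: 13 silyloxycyclopropane
Product: 16 (5R)-2,3,4,4-tetramethyl-5-(3-oxobutyl)cyclohepta-2,6-dien-1-one, via chloro ketone 14 (not isolated), via dienone ketal 15 (not isolated)
Conditions: FeCl3 (2.2 equiv), pyridine, DMF, 0 °C; NaOAc, MeOH, 60 °C; then 1 M HCl, THF, rt
Reagents that add atoms: water (O)
Why: Ito–Saegusa ring expansion: FeCl3 oxidizes the silyloxycyclopropane to an alkoxy radical, β-scission of the internal bond gives the ring-enlarged β-keto radical, which is trapped as the chloride; loss of HCl gives the cycloheptadienone and aqueous acid frees the methyl ketone, with the 5R centre untouched.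

Step 9
Reactants: 16 (5R)-2,3,4,4-tetramethyl-5-(3-oxobutyl)cyclohepta-2,6-dien-1-one
Product: 17 (1R,3aR,8aR)-1-hydroxy-1,4,4,5,6-pentamethyl-2,3,3a,4,8,8a-hexahydroazulen-7(1H)-one
Conditions: SmI2 (2.2 equiv), HMPA, THF, −78 °C, slow addition of 16; then pH 7 buffer
Reagents that add atoms: none
Why: Key step, SmI2 ketyl–olefin radical cyclization: the ketyl carbon adds 5-exo to the β-carbon of the disubstituted enone from the face of its tether (cis ring fusion) with the O–Sm group anti to the forming samarium enolate, which puts the hydroxyl cis to both ring-fusion hydrogens; the tetrasubstituted enone is protected as the samarium dienolate until work-up.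

Step 10
Reactants: 17 hydroxy enone
Product: 19 (1R,3aR,8aR)-1-hydroxy-1,4,4,6-tetramethyl-5-[(phenylsulfonyl)methyl]-2,3,3a,4,8,8a-hexahydroazulen-7(1H)-one, via allylic bromide 18 (not isolated)
Conditions: NBS, AIBN (cat.), PhCF3, 80 °C; then PhSO2Na, DMF, rt
Reagents that add atoms: sodium benzenesulfinate ([Na+].[O-]S(=O)c1ccccc1)
Why: Wohl–Ziegler bromination at the γ-methyl group (the most stabilized allylic radical; the ring γ-carbon is quaternary) followed by SN2 displacement with sulfinate.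

Step 11
Reactants: 20 cyclohexane-1,3-dione
Product: 21 3-methoxycyclohex-2-en-1-one
Conditions: MeOH, TsOH (cat.), 3 Å sieves, reflux
Reagents that add atoms: methanol (CO)
Why: Acid-catalysed vinylogous ester formation.

Step 12
Reactants: 21 3-methoxycyclohex-2-en-1-one
Product: 23 (6R)-6-[(tert-butyldimethylsilyl)oxy]-3-methoxycyclohex-2-en-1-one, via lithium alkoxide 22 (not isolated)
Conditions: LDA (LiN(i-Pr)2), THF, −78 °C; (+)-(camphorsulfonyl)oxaziridine, −78 °C; then TBSOTf, −78 to 0 °C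
Reagents that add atoms: (+)-(camphorsulfonyl)oxaziridine (CC1(C)C2CCC13CS(=O)(=O)N4OC34C2); tert-butyldimethylsilyl trifluoromethanesulfonate (CC(C)(C)[Si](C)(C)OS(=O)(=O)C(F)(F)F)
Why: Davis asymmetric hydroxylation of the kinetic α'-enolate (the chiral oxaziridine sets the 6R centre) followed by O-silylation of the lithium alkoxide.

Step 13
Reactants: 23 silyloxy vinylogous ester
Product: 25 (4R)-4-[(tert-butyldimethylsilyl)oxy]-3-methylcyclohex-2-en-1-one, via carbinol lithium alkoxide 24 (not isolated)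
Conditions: MeLi, Et2O, −78 °C; then 1 M HCl, THF, 0 °C
Reagents that add atoms: methyllithium ([Li]C); water (O)
Why: Stork–Danheiser transposition as in step 3; the silyloxy-bearing centre is not enolised and keeps its configuration.

Step 14
Reactants: 25 (4R)-silyloxy enone; 26 5-bromo-2-methylpent-2-ene
Product: 29 (3R,4R)-4-[(tert-butyldimethylsilyl)oxy]-3-methyl-3-(4-methylpent-3-en-1-yl)-2-[(methylsulfanyl)methyl]cyclohexan-1-one, via Grignard reagent 27 (not isolated), via silyl enol ether 28 (not isolated)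
Conditions: 26, Mg, THF; CuBr·SMe2 (10 mol%), Me3SiCl, HMPA, 25, THF, −78 °C; then MeSCH2Cl, ZnBr2 (cat.), CH2Cl2, rt
Reagents that add atoms: chloromethyl methyl sulfide (ClCSC)
Why: Cu-catalysed, Me3SiCl-accelerated conjugate addition anti to the γ-silyloxy group sets the quaternary centre (3R), and the regiodefined silyl enol ether is alkylated by the thionium ion (Paterson ZnBr2-catalysed thiomethylation); the new C-2 centre is lost in step 18.

Step 15
Reactants: 29 thiomethyl ketone
Product: 31 (3R,4R)-4-[(tert-butyldimethylsilyl)oxy]-3-{2-[(2R)-3,3-dimethyloxiran-2-yl]ethyl}-3-methyl-2-[(methylsulfonyl)methyl]cyclohexan-1-one, via sulfone alkene 30 (not isolated)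
Conditions: Oxone (KHSO5, 4 equiv), D-fructose-derived Shi ketone (0.3 equiv), K2CO3, Bu4NHSO4, MeCN–DMM–aq. buffer, 0 °C
Reagents that add atoms: potassium peroxymonosulfate ([K+].[O-]S(=O)(=O)OO)
Why: Oxone oxidizes the sulfide to the sulfone and the Shi dioxirane epoxidizes the trisubstituted alkene, the D-fructose-derived ketone giving the (R)-epoxide by the spiro transition-state model (Shi asymmetric epoxidation).

Step 16
Reactants: 31 epoxy sulfone
Product: 33 (3R,4R)-4-hydroxy-3-[(3R)-3-hydroxy-4-methylpent-4-en-1-yl]-3-methyl-2-[(methylsulfonyl)methyl]cyclohexan-1-one, via silyl allylic alcohol 32 (not isolated)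
Conditions: Cp2TiCl2 (2.2 equiv), Mn dust, THF, rt; then HF·pyridine, 0 °C
Reagents that add atoms: none
Why: Titanocene monochloride (trivalent titanium) opens the epoxide homolytically to the tertiary radical (Nugent–RajanBabu opening); a second equivalent traps it and β-hydride elimination gives the 1,1-disubstituted allylic alcohol with the carbinol configuration retained; HF·pyridine then removes the silyl group.

Step 17
Reactants: 33 keto diol sulfone
Product: 35 (3R,5aR,9aR)-3-hydroxy-2,2,5a-trimethyl-6-[(methylsulfonyl)methyl]octahydro-1-benzoxepin-7(2H)-one, via organomercurial 34 (not isolated)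
Conditions: Hg(O2CCF3)2, MeCN, 0 °C to rt; then Bu3SnH, 0 °C
Reagents that add atoms: none
Why: Intramolecular alkoxymercuration–demercuration: the ring hydroxyl attacks the mercurinium ion at its tertiary carbon (Markovnikov, 7-exo, no regiochemical alternative) to close the trans-fused oxepane, and Bu3SnH replaces mercury by hydrogen through the alkyl radical without touching the ketone.

Step 18
Reactants: 19 right-half sulfone; 35 left-half keto sulfone
Product: 38 (1R,3aR,8aR)-5-{2-[(3R,5aR,6R,7S,9aR)-3,7-dihydroxy-2,2,5a,7-tetramethyldecahydro-1-benzoxepin-6-yl]-1-(phenylsulfonyl)ethyl}-1-hydroxy-1,4,4,6-tetramethyl-2,3,3a,4,8,8a-hexahydroazulen-7(1H)-one, via enone 36 (not isolated), via Michael adduct 37 (not isolated)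
Conditions: 35, LiN(SiMe3)2 (2.1 equiv), THF, −78 to 0 °C; add to 19 + LiN(SiMe3)2 (2.1 equiv), −78 to 0 °C; then CeCl3, MeLi (excess), −78 °C; AcOH
Reagents that add atoms: methyllithium ([Li]C)
Why: E1cB loss of methanesulfinate unveils the α-methylene ketone, which takes up the sulfone-stabilized carbanion of 19 in a Michael addition; proton transfer from the new α-sulfonyl C–H to the ketone enolate (axial protonation, side chain equatorial, 6R) leaves the right half masked as its stabilized anion, so the organocerium reagent adds only to the left ketone, equatorially because the axial angular methyl blocks the axial path (7S, hydroxyl axial).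

Step 19
Reactants: 38 sulfone triol
Product: 39 (1R,3aR,8aR)-5-{2-[(3R,5aR,6R,7S,9aR)-3,7-dihydroxy-2,2,5a,7-tetramethyldecahydro-1-benzoxepin-6-yl]ethyl}-1-hydroxy-1,4,4,6-tetramethyl-2,3,3a,4,8,8a-hexahydroazulen-7(1H)-one
Conditions: SmI2 (2.5 equiv), HMPA, THF, −78 °C; pH 7 buffer; DBU (cat.), CH2Cl2, rt
Reagents that add atoms: none
Why: Reductive desulfonylation with SmI2: electron transfer to the γ-sulfonyl enone expels sulfinate to give the samarium dienolate, whose protonation and DBU equilibration give the conjugated tetrasubstituted enone; no stereocentre is touched.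

## Compound list

1 | 2-methylpentan-3-one | CCC(=O)C(C)C | starting material
2 | methyl acrylate | C=CC(=O)OC | starting material
3 | 2,4,4-trimethylcyclohexane-1,3-dione | CC1C(=O)CCC(C)(C)C1=O | intermediate
4 | 3-methoxy-2,6,6-trimethylcyclohex-2-en-1-one | COC1=C(C)C(=O)C(C)(C)CC1 | intermediate
5 | lithium 3-methoxy-1,2,6,6-tetramethylcyclohex-2-en-1-olate (racemic) | COC1=C(C)C(C)([O-])C(C)(C)CC1.[Li+] | intermediate
6 | 2,3,4,4-tetramethylcyclohex-2-en-1-one | CC1=C(C)C(C)(C)CCC1=O | intermediate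
7 | 2,3,4,4-tetramethylcyclohexa-2,5-dien-1-one | CC1=C(C)C(C)(C)C=CC1=O | intermediate
8 | but-3-en-2-one | CC(=O)C=C | starting material
9 | 2-(2-bromoethyl)-2-methyl-1,3-dioxolane | CC1(CCBr)OCCO1 | intermediate
10 | [2-(2-methyl-1,3-dioxolan-2-yl)ethyl]magnesium bromide | CC1(CC[Mg]Br)OCCO1 | intermediate
11 | bis[2-(2-methyl-1,3-dioxolan-2-yl)ethyl]zinc | CC1(CC[Zn]CCC2(C)OCCO2)OCCO1 | intermediate
12 | trimethyl{[(6R)-3,4,5,5-tetramethyl-6-[2-(2-methyl-1,3-dioxolan-2-yl)ethyl]cyclohexa-1,3-dien-2-yl]oxy}silane | CC1=C(C)C(C)(C)[C@H](CCC2(C)OCCO2)C=C1O[Si](C)(C)C | intermediate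
13 | (5R)-2,3,4,4-tetramethyl-5-[2-(2-methyl-1,3-dioxolan-2-yl)ethyl]-1-(trimethylsilyloxy)bicyclo[4.1.0]hept-2-ene, cyclopropane CH2 anti to the side chain | CC1=C(C)C(C)(C)[C@H](CCC2(C)OCCO2)[C@H]2C[C@@]12O[Si](C)(C)C | intermediate
14 | (5S)-6-chloro-2,3,4,4-tetramethyl-5-[2-(2-methyl-1,3-dioxolan-2-yl)ethyl]cyclohept-2-en-1-one (C-6 epimers; same spatial arrangement at C-5 as in 12) | CC1=C(C)C(C)(C)[C@H](CCC2(C)OCCO2)C(Cl)CC1=O | intermediate
15 | (5R)-2,3,4,4-tetramethyl-5-[2-(2-methyl-1,3-dioxolan-2-yl)ethyl]cyclohepta-2,6-dien-1-one | CC1=C(C)C(C)(C)[C@H](CCC2(C)OCCO2)C=CC1=O | intermediate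
16 | (5R)-2,3,4,4-tetramethyl-5-(3-oxobutyl)cyclohepta-2,6-dien-1-one | CC1=C(C)C(C)(C)[C@H](CCC(C)=O)C=CC1=O | intermediate
17 | (1R,3aR,8aR)-1-hydroxy-1,4,4,5,6-pentamethyl-2,3,3a,4,8,8a-hexahydroazulen-7(1H)-one | CC1=C(C)C(C)(C)[C@@H]2CC[C@@](C)(O)[C@@H]2CC1=O | intermediate
18 | (1R,3aR,8aR)-5-(bromomethyl)-1-hydroxy-1,4,4,6-tetramethyl-2,3,3a,4,8,8a-hexahydroazulen-7(1H)-one | CC1=C(CBr)C(C)(C)[C@@H]2CC[C@@](C)(O)[C@@H]2CC1=O | intermediate
19 | (1R,3aR,8aR)-1-hydroxy-1,4,4,6-tetramethyl-5-[(phenylsulfonyl)methyl]-2,3,3a,4,8,8a-hexahydroazulen-7(1H)-one | CC1=C(CS(=O)(=O)c2ccccc2)C(C)(C)[C@@H]2CC[C@@](C)(O)[C@@H]2CC1=O | intermediate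
20 | cyclohexane-1,3-dione | O=C1CCCC(=O)C1 | starting material
21 | 3-methoxycyclohex-2-en-1-one | COC1=CC(=O)CCC1 | intermediate
22 | lithium (1R)-4-methoxy-2-oxocyclohex-3-en-1-olate | COC1=CC(=O)[C@H]([O-])CC1.[Li+] | intermediate
23 | (6R)-6-[(tert-butyldimethylsilyl)oxy]-3-methoxycyclohex-2-en-1-one | COC1=CC(=O)[C@H](O[Si](C)(C)C(C)(C)C)CC1 | intermediate
24 | lithium (6R)-6-[(tert-butyldimethylsilyl)oxy]-3-methoxy-1-methylcyclohex-2-en-1-olate (C-1 epimers) | COC1=CC(C)([O-])[C@H](O[Si](C)(C)C(C)(C)C)CC1.[Li+] | intermediate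
25 | (4R)-4-[(tert-butyldimethylsilyl)oxy]-3-methylcyclohex-2-en-1-one | CC1=CC(=O)CC[C@H]1O[Si](C)(C)C(C)(C)C | intermediate
26 | 5-bromo-2-methylpent-2-ene | CC(C)=CCCBr | starting material
27 | (4-methylpent-3-en-1-yl)magnesium bromide | CC(C)=CCC[Mg]Br | intermediate
28 | tert-butyldimethyl{[(1R,2R)-2-methyl-2-(4-methylpent-3-en-1-yl)-4-(trimethylsilyloxy)cyclohex-3-en-1-yl]oxy}silane | C[Si](C)(C)OC1=C[C@@](C)(CCC=C(C)C)[C@H](O[Si](C)(C)C(C)(C)C)CC1 | intermediate
29 | (3R,4R)-4-[(tert-butyldimethylsilyl)oxy]-3-methyl-3-(4-methylpent-3-en-1-yl)-2-[(methylsulfanyl)methyl]cyclohexan-1-one (C-2 epimers) | CSCC1[C@@](C)(CCC=C(C)C)[C@H](O[Si](C)(C)C(C)(C)C)CCC1=O | intermediate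
30 | (3R,4R)-4-[(tert-butyldimethylsilyl)oxy]-3-methyl-3-(4-methylpent-3-en-1-yl)-2-[(methylsulfonyl)methyl]cyclohexan-1-one (C-2 epimers) | CS(=O)(=O)CC1[C@@](C)(CCC=C(C)C)[C@H](O[Si](C)(C)C(C)(C)C)CCC1=O | intermediate
31 | (3R,4R)-4-[(tert-butyldimethylsilyl)oxy]-3-{2-[(2R)-3,3-dimethyloxiran-2-yl]ethyl}-3-methyl-2-[(methylsulfonyl)methyl]cyclohexan-1-one (C-2 epimers) | CS(=O)(=O)CC1[C@@](C)(CC[C@H]2OC2(C)C)[C@H](O[Si](C)(C)C(C)(C)C)CCC1=O | intermediate
32 | (3R,4R)-4-[(tert-butyldimethylsilyl)oxy]-3-[(3R)-3-hydroxy-4-methylpent-4-en-1-yl]-3-methyl-2-[(methylsulfonyl)methyl]cyclohexan-1-one (C-2 epimers) | CS(=O)(=O)CC1[C@@](C)(CC[C@@H](O)C(C)=C)[C@H](O[Si](C)(C)C(C)(C)C)CCC1=O | intermediate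
33 | (3R,4R)-4-hydroxy-3-[(3R)-3-hydroxy-4-methylpent-4-en-1-yl]-3-methyl-2-[(methylsulfonyl)methyl]cyclohexan-1-one (C-2 epimers) | CS(=O)(=O)CC1[C@@](C)(CC[C@@H](O)C(C)=C)[C@H](O)CCC1=O | intermediate
34 | {[(3R,5aR,9aR)-3-hydroxy-2,5a-dimethyl-6-[(methylsulfonyl)methyl]-7-oxodecahydro-1-benzoxepin-2-yl]methyl}mercury trifluoroacetate (C-2 and C-6 epimers) | CS(=O)(=O)CC1[C@@]2(C)CC[C@@H](O)C(C)(C[Hg]OC(=O)C(F)(F)F)O[C@@H]2CCC1=O | intermediate
35 | (3R,5aR,9aR)-3-hydroxy-2,2,5a-trimethyl-6-[(methylsulfonyl)methyl]octahydro-1-benzoxepin-7(2H)-one (C-6 epimers) | CS(=O)(=O)CC1[C@@]2(C)CC[C@@H](O)C(C)(C)O[C@@H]2CCC1=O | intermediate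
36 | (3R,5aR,9aR)-3-hydroxy-2,2,5a-trimethyl-6-methylideneoctahydro-1-benzoxepin-7(2H)-one | C=C1[C@@]2(C)CC[C@@H](O)C(C)(C)O[C@@H]2CCC1=O | intermediate
37 | (1R,3aR,8aR)-1-hydroxy-5-{2-[(3R,5aR,6R,9aR)-3-hydroxy-2,2,5a-trimethyl-7-oxodecahydro-1-benzoxepin-6-yl]-1-(phenylsulfonyl)ethyl}-1,4,4,6-tetramethyl-2,3,3a,4,8,8a-hexahydroazulen-7(1H)-one (epimers at the sulfonyl carbon; present as its lithium salt) | CC1=C(C(C[C@@H]2[C@@]3(C)CC[C@@H](O)C(C)(C)O[C@@H]3CCC2=O)S(=O)(=O)c2ccccc2)C(C)(C)[C@@H]2CC[C@@](C)(O)[C@@H]2CC1=O | intermediate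
38 | (1R,3aR,8aR)-5-{2-[(3R,5aR,6R,7S,9aR)-3,7-dihydroxy-2,2,5a,7-tetramethyldecahydro-1-benzoxepin-6-yl]-1-(phenylsulfonyl)ethyl}-1-hydroxy-1,4,4,6-tetramethyl-2,3,3a,4,8,8a-hexahydroazulen-7(1H)-one (epimers at the sulfonyl carbon) | CC1=C(C(C[C@@H]2[C@@]3(C)CC[C@@H](O)C(C)(C)O[C@@H]3CC[C@]2(C)O)S(=O)(=O)c2ccccc2)C(C)(C)[C@@H]2CC[C@@](C)(O)[C@@H]2CC1=O | intermediate
39 | (1R,3aR,8aR)-5-{2-[(3R,5aR,6R,7S,9aR)-3,7-dihydroxy-2,2,5a,7-tetramethyldecahydro-1-benzoxepin-6-yl]ethyl}-1-hydroxy-1,4,4,6-tetramethyl-2,3,3a,4,8,8a-hexahydroazulen-7(1H)-one (CNP0397160.1) | CC1=C(CC[C@@H]2[C@@]3(C)CC[C@@H](O)C(C)(C)O[C@@H]3CC[C@]2(C)O)C(C)(C)[C@@H]2CC[C@@](C)(O)[C@@H]2CC1=O | target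

## Step count and risks

Total steps: 19. Longest linear sequence: 11 steps (1, 2, 3, 4, 6, 7, 8, 9, 10, 18, 19).

Steps most likely to fail:

Step 9 (SmI2 cyclization). Risks are over-reduction or dimerization of the dienone and the wrong carbinol configuration if samarium chelation overrides the anti arrangement. The fallback sets out from 16 and comes back at 17. The methyl ketone is converted under kinetic control (KN(SiMe3)2, PhNTf2, THF, −78 °C) into the enol triflate F1. A Pd-catalysed reductive Heck cyclization (Pd(OAc)2, PPh3, HCO2Na, DMF, 70 °C) closes the five-membered ring cis onto the disubstituted enone and gives the exo-methylene bicycle F2. Mukaiyama hydration (Co(acac)2, PhSiH3, O2, i-PrOH) then delivers oxygen to the tertiary radical from the convex face and gives 17.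

Step 17 (seven-membered alkoxymercuration). Ring closure may be slow relative to hydration or trifluoroacetate capture. The fallback sets out from 31 and comes back at 35. The epoxide is opened directly: TBSOTf (cat.), 2,6-di-tert-butyl-4-methylpyridine, CH2Cl2, −78 °C, the ring silyl ether attacking the silylated epoxide at its tertiary carbon (7-endo) with silyl transfer, gives the oxepane silyl ether F3. HF·pyridine then gives 35.

Step 18 (elimination, Michael addition and methyl addition in one flask). Risks are incomplete proton transfer, which would leave the left ketone as its enolate, and attack of MeLi on the right half. The fallback sets out from 35 and 18 and comes back at 39. DBU (CH2Cl2, rt) gives enone 36, which is isolated here. MeLi/CeCl3 (THF, −78 °C) adds equatorially to give the exocyclic-alkene diol F4. 9-BBN-H (THF, 60 °C) adds from the face opposite the axial methyl and hydroxyl groups, setting the 6R centre, and gives the alkylborane F5. A B-alkyl Suzuki coupling (Pd(dppf)Cl2, K3PO4, DMF–H2O, 50 °C) with allylic bromide 18, isolated from step 10 before the sulfinate is added, gives 39 directly.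

## Further compounds

F1 | step 9 | 4-[(1R)-2,2,3,4-tetramethyl-5-oxocyclohepta-3,6-dien-1-yl]but-1-en-2-yl trifluoromethanesulfonate | CC1=C(C)C(C)(C)[C@H](CCC(=C)OS(=O)(=O)C(F)(F)F)C=CC1=O
F2 | step 9 | (3aR,8aR)-4,4,5,6-tetramethyl-1-methylidene-2,3,3a,4,8,8a-hexahydroazulen-7(1H)-one | CC1=C(C)C(C)(C)[C@@H]2CCC(=C)[C@@H]2CC1=O
F3 | step 17 | (3R,5aR,9aR)-3-[(tert-butyldimethylsilyl)oxy]-2,2,5a-trimethyl-6-[(methylsulfonyl)methyl]octahydro-1-benzoxepin-7(2H)-one (C-6 epimers) | CS(=O)(=O)CC1[C@@]2(C)CC[C@@H](O[Si](C)(C)C(C)(C)C)C(C)(C)O[C@@H]2CCC1=O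
F4 | step 18 | (3R,5aR,7S,9aR)-2,2,5a,7-tetramethyl-6-methylidenedecahydro-1-benzoxepine-3,7-diol | C=C1[C@@]2(C)CC[C@@H](O)C(C)(C)O[C@@H]2CC[C@]1(C)O
F5 | step 18 | (3R,5aR,6R,7S,9aR)-6-[(9-borabicyclo[3.3.1]nonan-9-yl)methyl]-2,2,5a,7-tetramethyldecahydro-1-benzoxepine-3,7-diol | B1(C[C@@H]2[C@@]3(C)CC[C@@H](O)C(C)(C)O[C@@H]3CC[C@]2(C)O)C2CCCC1CCC2
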